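**Plan**

1. Locants (seco-clerodane style): ring C1–C10; C4 carries CO2Me (C18), C5 the exocyclic C19H–OAc, C8 a methyl, C9 a methyl and the 2-(3-furyl)ethyl chain; ring alkenes are C1=C2 (Z) and C3=C4.
2. Retrosynthetic cuts, last-made first: C1–C10 (ring closure), C4–C5 (alkenyl–alkenyl Suzuki), C19–O and C5–B (both from a C5≡C19 alkyne), then the C5–C10 bond of a cyclohexanone that carries C8 and C9.
3. Enabling feature: C10 is a neopentyl CH2 on the quaternary C9 (no β-hydrogen, inert to SN2, so its iodide can be carried through), and C1 is the δ-carbon of the C18 dienoate (activated alkenyl bromide). The cis C3=C4 and Z C1=C2 alkenes fold the chain so that C1 and C10 can meet.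
4. Forward: asymmetric conjugate methylation and alkylation of 2-methylcyclohexenone, ketol cleavage, alkyne formation, cis-diboration, acetoxylation and Suzuki coupling give the open-chain triene; nickel-catalysed reductive coupling then closes the ten-membered ring.
5. Stereochemistry: C8 from the chiral copper catalyst; C9 by enolate alkylation anti to the C8 methyl; the C19 enol acetate geometry from syn-diboration followed by retentive C–O and C–C couplings; the diene geometry from a Z-bromoenal and a Z-selective iodo-Wittig reaction.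

Key step: step 14

Remark: the phosphoramidite enantiomer in step 2 is taken to be the one that gives the (3R) enol ether; its mirror image would give the enantiomeric series.

**Route**

Step 1
Reactants: 1 2-(furan-3-yl)ethan-1-ol
Product: 2 3-(2-iodoethyl)furan
Conditions: PPh3, I2, imidazole, CH2Cl2, 0 °C → rt
Reagents that add atoms: iodine, II
Why: Appel-type iodination converts the unhindered primary alcohol into the iodide by SN2 displacement of the alkoxyphosphonium ion under neutral conditions that a 3-alkylfuran should tolerate.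

Step 2
Reactants: 3 2-methylcyclohex-2-en-1-one
Product: 5 trimethyl{[(3R)-2,3-dimethylcyclohex-1-en-1-yl]oxy}silane, via dimethylaluminium enolate 4 (not isolated)
Conditions: Me3Al, Cu(O2CC4H3S) (copper thiophene-2-carboxylate, 2 mol %), BINOL-derived phosphoramidite ligand (4 mol %), Et2O, −30 °C; then Me3SiOTf, −30 → 0 °C
Reagents that add atoms: trimethylaluminium, C[Al](C)C; trimethylsilyl trifluoromethanesulfonate, C[Si](C)(C)OS(=O)(=O)C(F)(F)F
Why: Copper-catalysed asymmetric conjugate addition of Me3Al to the α-substituted enone should set C8 (ring C3, R) under control of the chiral ligand, and O-silylation stores the regiodefined aluminium enolate as the tetrasubstituted silyl enol ether.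

Step 3
Reactants: 5 trimethyl{[(3R)-2,3-dimethylcyclohex-1-en-1-yl]oxy}silane + 2 3-(2-iodoethyl)furan
Product: 7 (2S,3R)-2-[2-(furan-3-yl)ethyl]-2,3-dimethylcyclohexan-1-one, via lithium enolate 6 (not isolated)
Conditions: MeLi, THF, 0 °C; then DMPU, 2, −78 °C → rt
Reagents that add atoms: none
Why: MeLi cleaves the Si–O bond to the regiodefined lithium enolate, whose SN2 C-alkylation should occur by axial attack on the face anti to the adjacent C8 methyl group, setting the quaternary centre C9 with the two methyl groups cis.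

Step 4
Reactants: 7 (2S,3R)-2-[2-(furan-3-yl)ethyl]-2,3-dimethylcyclohexan-1-one
Product: 9 (2S,3R)-2-[2-(furan-3-yl)ethyl]-6-hydroxy-2,3-dimethylcyclohexan-1-one (both C6 epimers), via potassium enolate 8 (not isolated)
Conditions: KN(SiMe3)2, THF, −78 °C; 2-(phenylsulfonyl)-3-phenyloxaziridine, −78 °C; AcOH quench
Reagents that add atoms: 2-(phenylsulfonyl)-3-phenyloxaziridine, O=S(=O)(N1OC1c1ccccc1)c1ccccc1
Why: Because C2 is quaternary the ketone can enolise only toward C6, and Davis oxaziridine hydroxylation of that potassium enolate gives the α-ketol, whose new carbinol centre is destroyed in the next step.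

Step 5
Reactants: 9 (2S,3R)-2-[2-(furan-3-yl)ethyl]-6-hydroxy-2,3-dimethylcyclohexan-1-one
Product: 10 methyl (2S,3R)-2-[2-(furan-3-yl)ethyl]-2,3-dimethyl-6-oxohexanoate
Conditions: Pb(OAc)4, MeOH/toluene (1:1), 0 °C
Reagents that add atoms: methanol, CO
Why: Criegee-type cleavage of the α-ketol with lead tetraacetate in methanol (through the methyl hemiketal) breaks the ring bond between the carbonyl and carbinol carbons, giving the ester (future C10) and the aldehyde (future C5) without touching either stereocentre.

Step 6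
Reactants: 10 methyl (2S,3R)-2-[2-(furan-3-yl)ethyl]-2,3-dimethyl-6-oxohexanoate
Product: 11 methyl (2S,3R)-2-[2-(furan-3-yl)ethyl]-2,3-dimethylhept-6-ynoate
Conditions: dimethyl (1-diazo-2-oxopropyl)phosphonate, K2CO3, MeOH, 0 °C → rt
Reagents that add atoms: dimethyl (1-diazo-2-oxopropyl)phosphonate, COP(=O)(OC)C(=[N+]=[N-])C(C)=O
Why: Seyferth–Gilbert homologation with the Ohira–Bestmann reagent converts the aldehyde, which has no α-stereocentre, into the terminal alkyne (adding C19) under carbonate/methanol conditions that leave the hindered methyl ester intact.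

Step 7
Reactants: 11 methyl (2S,3R)-2-[2-(furan-3-yl)ethyl]-2,3-dimethylhept-6-ynoate
Product: 12 (2S,3R)-2-[2-(furan-3-yl)ethyl]-2,3-dimethylhept-6-yn-1-ol
Conditions: LiAlH4, Et2O, 0 °C
Reagents that add atoms: none
Why: Hydride reduction of the α-quaternary ester with LiAlH4 gives the neopentyl alcohol, while the terminal alkyne and the furan are not reduced at 0 °C.

Step 8
Reactants: 12 (2S,3R)-2-[2-(furan-3-yl)ethyl]-2,3-dimethylhept-6-yn-1-ol
Product: 13 3-[(3S,4R)-3-(iodomethyl)-3,4-dimethyloct-7-yn-1-yl]furan
Conditions: PPh3, I2, imidazole, toluene, 80 °C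
Reagents that add atoms: iodine, II
Why: Garegg–Samuelsson (Appel-type) iodination at elevated temperature is the usual way to force SN2 displacement at a neopentyl carbinol without skeletal rearrangement, and the resulting neopentyl iodide is inert to substitution in the steps that follow.

Step 9
Reactants: 13 3-[(3S,4R)-3-(iodomethyl)-3,4-dimethyloct-7-yn-1-yl]furan
Product: 14 3-[(3S,4R,7E)-3-(iodomethyl)-3,4-dimethyl-7,8-bis(4,4,5,5-tetramethyl-1,3,2-dioxaborolan-2-yl)oct-7-en-1-yl]furan
Conditions: B2pin2, Pt(PPh3)4 (3 mol %), DMF, 80 °C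
Reagents that add atoms: bis(pinacolato)diboron, CC1(C)OB(OC1(C)C)B1OC(C)(C)C(C)(C)O1
Why: Platinum-catalysed diboration (Miyaura–Ishiyama) adds both boryl groups to the same face of the terminal alkyne, so the C5–B and C19–B bonds are cis, which fixes the later cis relationship of the C19 oxygen and C4.

Step 10
Reactants: 14 3-[(3S,4R,7E)-3-(iodomethyl)-3,4-dimethyl-7,8-bis(4,4,5,5-tetramethyl-1,3,2-dioxaborolan-2-yl)oct-7-en-1-yl]furan
Product: 15 (1E,5R,6S)-6-[2-(furan-3-yl)ethyl]-7-iodo-5,6-dimethyl-2-(4,4,5,5-tetramethyl-1,3,2-dioxaborolan-2-yl)hept-1-en-1-yl acetate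
Conditions: Cu(OAc)2 (2.2 equiv), DMAP (cat.), 4 Å MS, MeCN, air, 25–40 °C
Reagents that add atoms: copper diacetate, [Cu+2].CC([O-])=O.CC([O-])=O
Why: Copper-mediated oxidative C–O coupling of an alkenylboronate with acetate (Chan–Lam-type acyloxylation) proceeds with retention of alkene geometry and should take place at the unhindered terminal CH–B bond in preference to the internal alkyl-substituted C–B bond, giving the enol acetate with oxygen cis to the remaining boryl group.

Step 11
Reactants: 16 ethyl (Z)-3-bromoprop-2-enoate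
Product: 17 (Z)-3-bromoprop-2-enal
Conditions: i-Bu2AlH, CH2Cl2, −78 °C; Rochelle-salt work-up; kept as a cold CH2Cl2 solution
Reagents that add atoms: none
Why: Low-temperature i-Bu2AlH reduction stops at the tetrahedral aluminium hemiacetal, which on work-up releases the β-bromo enal without isomerisation of the cis alkene.

Step 12
Reactants: 17 (Z)-3-bromoprop-2-enal + 18 methyl 2-(triphenyl-λ5-phosphanylidene)acetate
Product: 20 methyl (2Z,4Z)-5-bromo-2-iodopenta-2,4-dienoate, via iodo ylide 19 (not isolated)
Conditions: 18, N-iodosuccinimide, CH2Cl2, −20 °C; then 17, −20 °C → rt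
Reagents that add atoms: N-iodosuccinimide, O=C1CCC(=O)N1I
Why: Iodination of the stabilised ylide followed by Wittig olefination of the enal should give the α-iodo dienoate with the ester trans to the new vinyl substituent (the usual outcome for α-halo stabilised ylides), which is the geometry required at C3=C4.

Step 13
Reactants: 15 (1E,5R,6S)-6-[2-(furan-3-yl)ethyl]-7-iodo-5,6-dimethyl-2-(4,4,5,5-tetramethyl-1,3,2-dioxaborolan-2-yl)hept-1-en-1-yl acetate + 20 methyl (2Z,4Z)-5-bromo-2-iodopenta-2,4-dienoate
Product: 21 methyl (2E,4Z)-2-[(1Z,5R,6S)-1-(acetyloxy)-6-[2-(furan-3-yl)ethyl]-7-iodo-5,6-dimethylhept-1-en-2-yl]-5-bromopenta-2,4-dienoate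
Conditions: Pd(PPh3)4 (10 mol %), CsF, THF, 45 °C
Reagents that add atoms: none
Why: Suzuki–Miyaura alkenyl–alkenyl coupling forms C4–C5 with retention at both partners, should be chemoselective for the α-iodo enoate C–I bond over the alkenyl bromide and the neopentyl iodide, and uses fluoride activation so that no hydroxide is present to cleave the enol acetate.

Step 14
Reactants: 21 methyl (2E,4Z)-2-[(1Z,5R,6S)-1-(acetyloxy)-6-[2-(furan-3-yl)ethyl]-7-iodo-5,6-dimethylhept-1-en-2-yl]-5-bromopenta-2,4-dienoate
Product: 22 methyl (1E,3Z,6R,7R,10Z)-10-[(acetyloxy)methylidene]-6-[2-(furan-3-yl)ethyl]-6,7-dimethylcyclodeca-1,3-diene-1-carboxylate (CNP0318171.1)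
Conditions: NiBr2(MeOCH2CH2OMe) (30 mol %), 4,4′-di-tert-butyl-2,2′-bipyridine (30 mol %), Mn powder, NaI (cat.), N,N-dimethylacetamide, 30 °C, syringe-pump addition of 21 (final 2 mM)
Reagents that add atoms: none
Why: Zerovalent nickel (bipyridine ligand) should insert into the alkenyl C1–Br bond, which is activated as the δ-position of the dienoate, with retention of the Z geometry, while monovalent nickel abstracts iodine from the neopentyl C10–I bond; the tethered C10 radical is then captured at the alkenylnickel centre and reductive elimination from trivalent nickel forms C1–C10, Mn returning the catalyst to its low-valent state. The closest known reaction type is the nickel/bipyridine reductive cross-electrophile coupling of alkenyl bromides with primary alkyl iodides, including its ring-forming intramolecular versions. The ten-membered carbocycle is closed as a macrocyclisation by C(sp2)–C(sp3) reductive elimination from an eleven-membered nickelacycle, not by radical addition to an alkene. No stereocentre is formed: the C1=C2 Z geometry comes from 21, and because only the Z alkenylnickel isomer can reach C10, any E/Z equilibration at nickel is funnelled to the ring-cis product. Cross- over homo-coupling follows from the two different activation modes (two-electron at C–Br, halogen-atom abstraction at C–I), and ring closure over dimerisation is secured by slow addition at high dilution and by the folded chain (cis C3=C4, Z C1=C2, fully substituted C9 next to the C8 methyl); C9 is quaternary, so the C10–nickel intermediate has no β-hydrogen, and the enol acetate, ester and furan should not be reduced by Mn.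

**Compound list**

1 | 2-(furan-3-yl)ethan-1-ol | OCCc1ccoc1 | starting material
2 | 3-(2-iodoethyl)furan | ICCc1ccoc1 | intermediate
3 | 2-methylcyclohex-2-en-1-one | CC1=CCCCC1=O | starting material
4 | dimethyl{[(3R)-2,3-dimethylcyclohex-1-en-1-yl]oxy}alumane (aluminium enolate) | C[Al](C)OC1=C(C)[C@H](C)CCC1 | intermediate
5 | trimethyl{[(3R)-2,3-dimethylcyclohex-1-en-1-yl]oxy}silane | C[Si](C)(C)OC1=C(C)[C@H](C)CCC1 | intermediate
6 | lithium (3R)-2,3-dimethylcyclohex-1-en-1-olate | [Li]OC1=C(C)[C@H](C)CCC1 | intermediate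
7 | (2S,3R)-2-[2-(furan-3-yl)ethyl]-2,3-dimethylcyclohexan-1-one | O=C1[C@@](C)(CCc2ccoc2)[C@H](C)CCC1 | intermediate
8 | potassium (5R,6S)-6-[2-(furan-3-yl)ethyl]-5,6-dimethylcyclohex-1-en-1-olate | [K]OC1=CCC[C@@H](C)[C@]1(C)CCc1ccoc1 | intermediate
9 | (2S,3R)-2-[2-(furan-3-yl)ethyl]-6-hydroxy-2,3-dimethylcyclohexan-1-one (both C6 epimers) | O=C1[C@@](C)(CCc2ccoc2)[C@H](C)CCC1O | intermediate
10 | methyl (2S,3R)-2-[2-(furan-3-yl)ethyl]-2,3-dimethyl-6-oxohexanoate | COC(=O)[C@@](C)(CCc1ccoc1)[C@H](C)CCC=O | intermediate
11 | methyl (2S,3R)-2-[2-(furan-3-yl)ethyl]-2,3-dimethylhept-6-ynoate | COC(=O)[C@@](C)(CCc1ccoc1)[C@H](C)CCC#C | intermediate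
12 | (2S,3R)-2-[2-(furan-3-yl)ethyl]-2,3-dimethylhept-6-yn-1-ol | OC[C@@](C)(CCc1ccoc1)[C@H](C)CCC#C | intermediate
13 | 3-[(3S,4R)-3-(iodomethyl)-3,4-dimethyloct-7-yn-1-yl]furan | IC[C@@](C)(CCc1ccoc1)[C@H](C)CCC#C | intermediate
14 | 3-[(3S,4R,7E)-3-(iodomethyl)-3,4-dimethyl-7,8-bis(4,4,5,5-tetramethyl-1,3,2-dioxaborolan-2-yl)oct-7-en-1-yl]furan (the two boryl groups cis) | IC[C@@](C)(CCc1ccoc1)[C@H](C)CC/C(B1OC(C)(C)C(C)(C)O1)=C/B1OC(C)(C)C(C)(C)O1 | intermediate
15 | (1E,5R,6S)-6-[2-(furan-3-yl)ethyl]-7-iodo-5,6-dimethyl-2-(4,4,5,5-tetramethyl-1,3,2-dioxaborolan-2-yl)hept-1-en-1-yl acetate (OAc cis to boron) | IC[C@@](C)(CCc1ccoc1)[C@H](C)CC/C(B1OC(C)(C)C(C)(C)O1)=C/OC(C)=O | intermediate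
16 | ethyl (Z)-3-bromoprop-2-enoate | CCOC(=O)/C=C\Br | starting material
17 | (Z)-3-bromoprop-2-enal | O=C/C=C\Br | intermediate
18 | methyl 2-(triphenyl-λ5-phosphanylidene)acetate | COC(=O)C=P(c1ccccc1)(c1ccccc1)c1ccccc1 | starting material
19 | methyl 2-iodo-2-(triphenyl-λ5-phosphanylidene)acetate | COC(=O)C(I)=P(c1ccccc1)(c1ccccc1)c1ccccc1 | intermediate
20 | methyl (2Z,4Z)-5-bromo-2-iodopenta-2,4-dienoate | COC(=O)/C(I)=C/C=C\Br | intermediate
21 | methyl (2E,4Z)-2-[(1Z,5R,6S)-1-(acetyloxy)-6-[2-(furan-3-yl)ethyl]-7-iodo-5,6-dimethylhept-1-en-2-yl]-5-bromopenta-2,4-dienoate | COC(=O)C(=C/C=C\Br)/C(CC[C@H]([C@](CI)(C)CCc1ccoc1)C)=C\OC(C)=O | intermediate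
22 | methyl (1E,3Z,6R,7R,10Z)-10-[(acetyloxy)methylidene]-6-[2-(furan-3-yl)ethyl]-6,7-dimethylcyclodeca-1,3-diene-1-carboxylate | COC(=O)/C1=C/C=C\C[C@@](C)(CCc2ccoc2)[C@H](C)CC\C1=C\OC(C)=O | target

**Count and risks**

Total steps: 14. Longest linear sequence: 11 steps (steps 2–10, 13, 14).

Step 14 (ring closure). The likely failure is intermolecular coupling to dimers and oligomers, or simple hydrodehalogenation, outrunning closure of the strained ten-membered ring. The C10 radical might also cyclise onto the nearby enol acetate alkene instead of being captured at nickel. Fallback, from 21: chemoselective insertion of zinc (Zn dust, LiCl, THF, 40 °C) into the neopentyl C–I bond, the alkenyl bromide staying intact, should give the C10 alkylzinc iodide F1. This is then closed by a palladium-catalysed intramolecular Negishi coupling (Pd(OAc)2, SPhos, THF, high dilution), a two-electron pathway with no free alkyl radical and no β-hydrogen on the alkylmetal, returning to the route at 22.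

Step 10 (mono-acetoxylation). The likely failure is oxidation at both C–B bonds or at the internal boron, or protodeboronation, so that the regiochemistry of C–O bond formation is lost. Fallback, from 13: syn-bromoboration of the alkyne with BBr3 (CH2Cl2, −78 °C; bromine to C5, boron to C19) and treatment with aqueous KHF2 should give potassium [(1Z,5R,6S)-2-bromo-6-[2-(furan-3-yl)ethyl]-7-iodo-5,6-dimethylhept-1-en-1-yl]trifluoroborate F2, which has only one C–B bond. Copper-catalysed acetoxylation (Cu(OAc)2, DMAP, KOAc, 4 Å MS, O2) then gives (1Z,5R,6S)-2-bromo-6-[2-(furan-3-yl)ethyl]-7-iodo-5,6-dimethylhept-1-en-1-yl acetate F3 with retention. Miyaura borylation of the C–Br bond (PdCl2(dppf), B2pin2, KOAc, dioxane) returns to the route at 15.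

Step 3 (quaternary centre). The likely failure is E2 elimination of the iodide to 3-vinylfuran by the hindered, basic tetrasubstituted enolate, or O-alkylation, leaving the quaternary centre unformed. Fallback, from 5: the lithium enolate (MeLi, THF) is instead trapped with acetaldehyde at −78 °C, again anti to the C8 methyl, to give (2R,3R)-2-(1-hydroxyethyl)-2,3-dimethylcyclohexan-1-one F4. Burgess dehydration (toluene, 80 °C) gives (2S,3R)-2-ethenyl-2,3-dimethylcyclohexan-1-one F5. Hydroboration with 9-borabicyclo[3.3.1]nonane gives (2S,3R)-2-[2-(9-borabicyclo[3.3.1]nonan-9-yl)ethyl]-2,3-dimethylcyclohexan-1-one F6, which is used directly in a B-alkyl Suzuki coupling with 3-bromofuran (PdCl2(dppf), aqueous K3PO4, THF/DMF), returning to the route at 7.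

**Further compounds**

F1 | step 14 | alkylzinc iodide of 21 (C10–ZnI in place of C10–I) | COC(=O)C(=C/C=C\Br)/C(CC[C@H]([C@](C[Zn]I)(C)CCc1ccoc1)C)=C\OC(C)=O
F2 | step 10 | potassium [(1Z,5R,6S)-2-bromo-6-[2-(furan-3-yl)ethyl]-7-iodo-5,6-dimethylhept-1-en-1-yl]trifluoroborate | IC[C@@](C)(CCc1ccoc1)[C@H](C)CC/C(Br)=C/[B-](F)(F)F.[K+]
F3 | step 10 | (1Z,5R,6S)-2-bromo-6-[2-(furan-3-yl)ethyl]-7-iodo-5,6-dimethylhept-1-en-1-yl acetate | IC[C@@](C)(CCc1ccoc1)[C@H](C)CC/C(Br)=C/OC(C)=O
F4 | step 3 | (2R,3R)-2-(1-hydroxyethyl)-2,3-dimethylcyclohexan-1-one (both carbinol epimers) | O=C1[C@@](C)(C(C)O)[C@H](C)CCC1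
F5 | step 3 | (2S,3R)-2-ethenyl-2,3-dimethylcyclohexan-1-one | O=C1[C@@](C)(C=C)[C@H](C)CCC1
F6 | step 3 | (2S,3R)-2-[2-(9-borabicyclo[3.3.1]nonan-9-yl)ethyl]-2,3-dimethylcyclohexan-1-one | O=C1[C@@](C)(CCB2C3CCCC2CCC3)[C@H](C)CCC1
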